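**Retrosynthetic overview**

1. The quinone is made last by oxidation and selective hydrolysis of a 3‑alkyl‑1,2,4,5‑tetramethoxybenzene; the aryl–CH2 bond comes from the aryllithium and an (E)‑allylic bromide whose E‑alkene is taken from geraniol.
2. Ring numbering of the 2,6,6‑trimethylcyclohex‑2‑enyl ring: C1 (stereocentre with the side chain), C2 (methyl‑bearing), C3, C4, C5, C6 (gem‑dimethyl). The C2 methyl and C2=C3 come from a C2 ketone (enol triflate, iron‑catalysed methylation), the ketone from a C2 nitro group, and the C4–C5 single bond from a C4=C5 alkene.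
3. Key disconnection: the carbocycle is assembled in one pot from isobutyraldehyde (C5, C6, both methyls), a geraniol‑derived nitroalkene (C1, C2, side chain) and triphenyl(vinyl)phosphonium bromide (C3, C4). The events are enamine Michael addition (C1–C6, sets C1), nitronate Michael addition (C2–C3), then ring closure between C4 and C5 by intramolecular Wittig reaction.
4. Enabling feature: the quaternary gem‑dimethyl carbon C6 sits between the CH2 C5 and the stereogenic C1, which is an isobutyraldehyde unit attached to C1. After the Michael step its aldehyde carbon C5 is non‑enolizable and neopentylic, so it survives strong base until the ylide at C4 attacks it.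
5. Ring order: only the cyclohexene ring is formed (step 4); the quinone ring is bought as the arene.

Key step: step 4

Assumption: the (1S,2S)‑configured amine–thiourea catalyst of step 4 is taken to direct the enamine to the Re face of C1 of the nitroalkene; if the sense were opposite, its (1R,2R) antipode is the catalyst to use.

**Route**

Step 1
Reactants: 1 geraniol
Product: 2 tert-butyl{[(2E)-3,7-dimethylocta-2,6-dien-1-yl]oxy}diphenylsilane
Conditions: t-BuPh2SiCl, imidazole, DMF, rt
Reagents that add atoms: tert-butyl(chloro)diphenylsilane, CC(C)(C)[Si](Cl)(c1ccccc1)c1ccccc1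
Why: Imidazole‑promoted silylation of the primary allylic alcohol gives a silyl ether that is stable through steps 2–8 and inductively deactivates the neighbouring 2,3‑alkene.

Step 2
Reactants: 2 tert-butyl{[(2E)-3,7-dimethylocta-2,6-dien-1-yl]oxy}diphenylsilane
Product: 4 (4E)-6-[(tert-butyldiphenylsilyl)oxy]-4-methylhex-4-enal, via terminal epoxide 3 (not isolated)
Conditions: mCPBA (1.0 equiv), CH2Cl2, −20 → 0 °C; then H5IO6, THF/H2O, 0 °C
Reagents that add atoms: 3-chloroperoxybenzoic acid, O=C(OO)c1cccc(Cl)c1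
Why: Prilezhaev epoxidation should take the more electron‑rich terminal trisubstituted alkene, and periodic acid then opens the epoxide and cleaves the glycol (Malaprade‑type cleavage) to the aldehyde with loss of acetone.

Step 3
Reactants: 4 (4E)-6-[(tert-butyldiphenylsilyl)oxy]-4-methylhex-4-enal; 5 nitromethane
Product: 7 tert-butyl{[(2E,6E)-3-methyl-7-nitrohepta-2,6-dien-1-yl]oxy}diphenylsilane, via nitro alcohol 6 (not isolated)
Conditions: Et3N (cat.), THF, 0 °C → rt; then MeSO2Cl, Et3N, CH2Cl2, −20 → 0 °C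
Reagents that add atoms: none
Why: Henry (nitroaldol) addition followed by mesylation and E1cB elimination should give the conjugated nitroalkene with the thermodynamically preferred E geometry.

Step 4
Reactants: 7 tert-butyl{[(2E,6E)-3-methyl-7-nitrohepta-2,6-dien-1-yl]oxy}diphenylsilane; 8 isobutyraldehyde; 9 triphenyl(vinyl)phosphonium bromide
Product: 12 tert-butyl{[(2E)-5-[(1S)-2,2-dimethyl-6-nitrocyclohex-3-en-1-yl]-3-methylpent-2-en-1-yl]oxy}diphenylsilane (both epimers at the nitro carbon), via nitro aldehyde 10 (not isolated), via phosphorus ylide 11 (not isolated)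
Conditions: 8 (3 equiv), 1-[(1S,2S)-2-aminocyclohexyl]-3-[3,5-bis(trifluoromethyl)phenyl]thiourea (15 mol%), H2O (5 equiv), CH2Cl2, rt; volatiles removed; then 9, KN(SiMe3)2 (2.2 equiv, two portions), THF, −40 → 45 °C; AcOH quench
Reagents that add atoms: none
Why: Proposed new method: the catalyst amine condenses with 8 to an enamine whose carbon C6 adds to C1 of nitroalkene 7 held by the thiourea, giving 10; its nitronate carbon C2 then adds to the vinylphosphonium salt 9, and the second equivalent of base converts the adduct into ylide 11, whose carbon C4 attacks the aldehyde carbon C5 in an intramolecular Wittig olefination (C4=C5). The closest known reaction types are the amine–thiourea Michael addition of α,α‑disubstituted aldehydes to nitroalkenes, the one‑pot nitronate Michael/intramolecular Horner–Wadsworth–Emmons cyclohexene annulation with vinylphosphonates, and the vinylphosphonium Michael/Wittig annulation. The six‑membered ring closes by 6‑exo‑trig attack of the ylide carbon on the carbonyl group, and collapse of the oxaphosphetane gives the endocyclic cis alkene. The only stereocentre that is kept, C1, is set in the first event by the catalyst, which should deliver the enamine to the Re face of C1; the nitro‑bearing C2 forms as a mixture that is erased in step 6. The step needs mono‑addition of the nitronate and an aldehyde that survives strong base: the gem‑dimethyl group at C6 makes the aldehyde of 10 non‑enolizable and neopentylic, so it cannot self‑condense or epimerise, and the six‑membered closure should outrun intermolecular reactions.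

Step 5
Reactants: 12 tert-butyl{[(2E)-5-[(1S)-2,2-dimethyl-6-nitrocyclohex-3-en-1-yl]-3-methylpent-2-en-1-yl]oxy}diphenylsilane
Product: 13 tert-butyl{[(2E)-5-[(1S)-2,2-dimethyl-6-nitrocyclohexyl]-3-methylpent-2-en-1-yl]oxy}diphenylsilane
Conditions: H2 (3 atm), RhCl(PPh3)3 (5 mol%), benzene/EtOH, rt
Reagents that add atoms: none
Why: Homogeneous hydrogenation with RhCl(PPh3)3 should saturate the cis‑disubstituted C4=C5 ring alkene and leave the trisubstituted chain alkene, the aliphatic nitro group and the silyl ether, because this catalyst discriminates strongly by alkene substitution.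

Step 6
Reactants: 13 tert-butyl{[(2E)-5-[(1S)-2,2-dimethyl-6-nitrocyclohexyl]-3-methylpent-2-en-1-yl]oxy}diphenylsilane
Product: 15 (2S)-2-[(3E)-5-[(tert-butyldiphenylsilyl)oxy]-3-methylpent-3-en-1-yl]-3,3-dimethylcyclohexan-1-one, via sodium nitronate 14 (not isolated)
Conditions: NaOMe, MeOH, 0 °C; then TiCl3 (aq.), NH4OAc buffer (pH 5–6), rt
Reagents that add atoms: water, O
Why: Reductive Nef reaction: titanium trichloride reduces the nitronate to the imine, which hydrolyses in the buffered medium to the C2 ketone under conditions too mild to enolise the hindered C1 position.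

Step 7
Reactants: 15 (2S)-2-[(3E)-5-[(tert-butyldiphenylsilyl)oxy]-3-methylpent-3-en-1-yl]-3,3-dimethylcyclohexan-1-one
Product: 17 (6S)-6-[(3E)-5-[(tert-butyldiphenylsilyl)oxy]-3-methylpent-3-en-1-yl]-5,5-dimethylcyclohex-1-en-1-yl trifluoromethanesulfonate, via lithium enolate 16 (not isolated)
Conditions: LiN(iPr)2, THF, −78 °C; then PhNTf2, −78 → 0 °C
Reagents that add atoms: N-phenylbis(trifluoromethanesulfonimide), O=S(=O)(N(c1ccccc1)S(=O)(=O)C(F)(F)F)C(F)(F)F
Why: Kinetic deprotonation should occur at the C3 methylene and not at the C1 methine flanked by the quaternary C6, so O‑triflation of the enolate fixes the C2=C3 position and leaves the C1 stereocentre untouched.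

Step 8
Reactants: 17 (6S)-6-[(3E)-5-[(tert-butyldiphenylsilyl)oxy]-3-methylpent-3-en-1-yl]-5,5-dimethylcyclohex-1-en-1-yl trifluoromethanesulfonate
Product: 18 tert-butyl{[(2E)-3-methyl-5-[(1S)-2,6,6-trimethylcyclohex-2-en-1-yl]pent-2-en-1-yl]oxy}diphenylsilane
Conditions: MeMgBr, Fe(acac)3 (5 mol%), THF/N-methylpyrrolidone, −30 °C
Reagents that add atoms: methylmagnesium bromide, C[Mg]Br
Why: Iron‑catalysed Kumada‑type cross‑coupling of the alkenyl triflate with the methyl Grignard reagent should install the C2 methyl group with the alkene held at C2=C3, completing the 2,6,6‑trimethylcyclohex‑2‑enyl ring.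

Step 9
Reactants: 18 tert-butyl{[(2E)-3-methyl-5-[(1S)-2,6,6-trimethylcyclohex-2-en-1-yl]pent-2-en-1-yl]oxy}diphenylsilane
Product: 19 (2E)-3-methyl-5-[(1S)-2,6,6-trimethylcyclohex-2-en-1-yl]pent-2-en-1-ol
Conditions: Bu4NF, THF, rt
Reagents that add atoms: none
Why: Fluoride cleaves the Si–O bond (desilylation) without affecting the two trisubstituted alkenes.

Step 10
Reactants: 19 (2E)-3-methyl-5-[(1S)-2,6,6-trimethylcyclohex-2-en-1-yl]pent-2-en-1-ol
Product: 20 (6S)-6-[(3E)-5-bromo-3-methylpent-3-en-1-yl]-1,5,5-trimethylcyclohex-1-ene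
Conditions: PBr3 (0.4 equiv), pyridine (cat.), Et2O, −10 °C
Reagents that add atoms: phosphorus tribromide, BrP(Br)Br
Why: PBr3 converts the primary allylic alcohol through a phosphite ester and SN2 displacement by bromide into the allylic bromide with retention of the E geometry, as for geranyl bromide.

Step 11
Reactants: 20 (6S)-6-[(3E)-5-bromo-3-methylpent-3-en-1-yl]-1,5,5-trimethylcyclohex-1-ene; 21 1,2,4,5-tetramethoxybenzene
Product: 23 1,2,4,5-tetramethoxy-3-[(2E)-3-methyl-5-[(1S)-2,6,6-trimethylcyclohex-2-en-1-yl]pent-2-en-1-yl]benzene, via aryllithium 22 (not isolated)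
Conditions: 21, n-BuLi, Me2NCH2CH2NMe2, THF, 0 °C; then CuI (10 mol%), 20, −78 °C → rt
Reagents that add atoms: none
Why: Directed ortho‑lithiation of 21 between two methoxy groups gives 22, and copper‑catalysed SN2 alkylation with the primary allylic bromide should form the aryl–CH2 bond without allylic transposition.

Step 12
Reactants: 23 1,2,4,5-tetramethoxy-3-[(2E)-3-methyl-5-[(1S)-2,6,6-trimethylcyclohex-2-en-1-yl]pent-2-en-1-yl]benzene
Product: 24 2,5-dimethoxy-3-[(2E)-3-methyl-5-[(1S)-2,6,6-trimethylcyclohex-2-en-1-yl]pent-2-en-1-yl]cyclohexa-2,5-diene-1,4-dione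
Conditions: (NH4)2Ce(NO3)6, MeCN/H2O, 0 °C
Reagents that add atoms: water, O
Why: Oxidative demethylation of a para‑dimethoxy pair gives the 1,4‑benzoquinone, and both possible pairs lead to the same 2,5‑dimethoxy‑3‑alkylquinone because the arene is symmetric about the alkylated carbon.

Step 13
Reactants: 24 2,5-dimethoxy-3-[(2E)-3-methyl-5-[(1S)-2,6,6-trimethylcyclohex-2-en-1-yl]pent-2-en-1-yl]cyclohexa-2,5-diene-1,4-dione
Product: 25 2-hydroxy-5-methoxy-3-[(2E)-3-methyl-5-[(1S)-2,6,6-trimethylcyclohex-2-en-1-yl]pent-2-en-1-yl]cyclohexa-2,5-diene-1,4-dione (CNP0018448.1)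
Conditions: HClO4 (aq.), THF, 0 °C → rt
Reagents that add atoms: water, O
Why: Acid‑catalysed addition–elimination of water at a vinylogous ester: the methoxy group squeezed between a carbonyl and the alkyl chain is twisted out of conjugation and should hydrolyse preferentially, while the unhindered methoxy group is retained, giving the 2‑hydroxy‑5‑methoxy pattern.

**Compound list**

1 | geraniol | OC/C=C(\C)CCC=C(C)C | starting material
2 | tert-butyl{[(2E)-3,7-dimethylocta-2,6-dien-1-yl]oxy}diphenylsilane | CC(C)=CCC/C(C)=C/CO[Si](c1ccccc1)(c1ccccc1)C(C)(C)C | intermediate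
3 | tert-butyl{[(2E)-5-(3,3-dimethyloxiran-2-yl)-3-methylpent-2-en-1-yl]oxy}diphenylsilane (racemic epoxide) | CC1(C)OC1CC/C(C)=C/CO[Si](c1ccccc1)(c1ccccc1)C(C)(C)C | intermediate
4 | (4E)-6-[(tert-butyldiphenylsilyl)oxy]-4-methylhex-4-enal | O=CCC/C(C)=C/CO[Si](c1ccccc1)(c1ccccc1)C(C)(C)C | intermediate
5 | nitromethane | C[N+](=O)[O-] | starting material
6 | (5E)-7-[(tert-butyldiphenylsilyl)oxy]-5-methyl-1-nitrohept-5-en-2-ol | O=[N+]([O-])CC(O)CC/C(C)=C/CO[Si](c1ccccc1)(c1ccccc1)C(C)(C)C | intermediate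
7 | tert-butyl{[(2E,6E)-3-methyl-7-nitrohepta-2,6-dien-1-yl]oxy}diphenylsilane | O=[N+]([O-])/C=C/CC/C(C)=C/CO[Si](c1ccccc1)(c1ccccc1)C(C)(C)C | intermediate
8 | isobutyraldehyde (2-methylpropanal) | CC(C)C=O | starting material
9 | triphenyl(vinyl)phosphonium bromide | C=C[P+](c1ccccc1)(c1ccccc1)c1ccccc1.[Br-] | starting material
10 | (3S,6E)-8-[(tert-butyldiphenylsilyl)oxy]-2,2,6-trimethyl-3-(nitromethyl)oct-6-enal | O=CC(C)(C)[C@@H](C[N+](=O)[O-])CC/C(C)=C/CO[Si](c1ccccc1)(c1ccccc1)C(C)(C)C | intermediate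
11 | (3S,6E)-8-[(tert-butyldiphenylsilyl)oxy]-2,2,6-trimethyl-3-[1-nitro-3-(triphenylphosphoranylidene)propyl]oct-6-enal | O=CC(C)(C)[C@@H](C(CC=P(c1ccccc1)(c1ccccc1)c1ccccc1)[N+](=O)[O-])CC/C(C)=C/CO[Si](c1ccccc1)(c1ccccc1)C(C)(C)C | intermediate
12 | tert-butyl{[(2E)-5-[(1S)-2,2-dimethyl-6-nitrocyclohex-3-en-1-yl]-3-methylpent-2-en-1-yl]oxy}diphenylsilane | O=[N+]([O-])C1CC=CC(C)(C)[C@@H]1CC/C(C)=C/CO[Si](c1ccccc1)(c1ccccc1)C(C)(C)C | intermediate
13 | tert-butyl{[(2E)-5-[(1S)-2,2-dimethyl-6-nitrocyclohexyl]-3-methylpent-2-en-1-yl]oxy}diphenylsilane | O=[N+]([O-])C1CCCC(C)(C)[C@@H]1CC/C(C)=C/CO[Si](c1ccccc1)(c1ccccc1)C(C)(C)C | intermediate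
14 | sodium nitronate of 13 | [Na+].[O-][N+]([O-])=C1CCCC(C)(C)[C@@H]1CC/C(C)=C/CO[Si](c1ccccc1)(c1ccccc1)C(C)(C)C | intermediate
15 | (2S)-2-[(3E)-5-[(tert-butyldiphenylsilyl)oxy]-3-methylpent-3-en-1-yl]-3,3-dimethylcyclohexan-1-one | O=C1CCCC(C)(C)[C@@H]1CC/C(C)=C/CO[Si](c1ccccc1)(c1ccccc1)C(C)(C)C | intermediate
16 | lithium enolate of 15 (C2=C3) | [Li+].[O-]C1=CCCC(C)(C)[C@@H]1CC/C(C)=C/CO[Si](c1ccccc1)(c1ccccc1)C(C)(C)C | intermediate
17 | (6S)-6-[(3E)-5-[(tert-butyldiphenylsilyl)oxy]-3-methylpent-3-en-1-yl]-5,5-dimethylcyclohex-1-en-1-yl trifluoromethanesulfonate | O=S(=O)(OC1=CCCC(C)(C)[C@@H]1CC/C(C)=C/CO[Si](c1ccccc1)(c1ccccc1)C(C)(C)C)C(F)(F)F | intermediate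
18 | tert-butyl{[(2E)-3-methyl-5-[(1S)-2,6,6-trimethylcyclohex-2-en-1-yl]pent-2-en-1-yl]oxy}diphenylsilane | CC1=CCCC(C)(C)[C@@H]1CC/C(C)=C/CO[Si](c1ccccc1)(c1ccccc1)C(C)(C)C | intermediate
19 | (2E)-3-methyl-5-[(1S)-2,6,6-trimethylcyclohex-2-en-1-yl]pent-2-en-1-ol | CC1=CCCC(C)(C)[C@@H]1CC/C(C)=C/CO | intermediate
20 | (6S)-6-[(3E)-5-bromo-3-methylpent-3-en-1-yl]-1,5,5-trimethylcyclohex-1-ene | CC1=CCCC(C)(C)[C@@H]1CC/C(C)=C/CBr | intermediate
21 | 1,2,4,5-tetramethoxybenzene | COc1cc(OC)c(OC)cc1OC | starting material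
22 | (2,3,5,6-tetramethoxyphenyl)lithium | [Li]c1c(OC)c(OC)cc(OC)c1OC | intermediate
23 | 1,2,4,5-tetramethoxy-3-[(2E)-3-methyl-5-[(1S)-2,6,6-trimethylcyclohex-2-en-1-yl]pent-2-en-1-yl]benzene | COc1cc(OC)c(OC)c(C/C=C(\C)CC[C@@H]2C(C)=CCCC2(C)C)c1OC | intermediate
24 | 2,5-dimethoxy-3-[(2E)-3-methyl-5-[(1S)-2,6,6-trimethylcyclohex-2-en-1-yl]pent-2-en-1-yl]cyclohexa-2,5-diene-1,4-dione | COC1=CC(=O)C(OC)=C(C/C=C(\C)CC[C@@H]2C(C)=CCCC2(C)C)C1=O | intermediate
25 | 2-hydroxy-5-methoxy-3-[(2E)-3-methyl-5-[(1S)-2,6,6-trimethylcyclohex-2-en-1-yl]pent-2-en-1-yl]cyclohexa-2,5-diene-1,4-dione | COC1=CC(=O)C(O)=C(C/C=C(\C)CC[C@@H]2C(C)=CCCC2(C)C)C1=O | target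

**Count and risks**

Total step count: 13. Longest linear sequence: 13 steps (1 to 25); arene 21 enters in step 11.

Steps most likely to fail:

Step 4 (Proposed new method). Proton transfer from the acidic nitro C–H to the ylide may stall the sequence before olefination, the nitronate may add twice to the vinylphosphonium salt, or strong base may trigger retro‑Michael cleavage. The fallback uses known reactions only and sets out from 7. The amine‑catalysed Michael addition is run alone and 10 is isolated. Wittig methylenation of the neopentyl aldehyde (Ph3P=CH2, THF, 0 °C) gives the terminal alkene F1. Palladium‑catalysed Tsuji–Trost mono‑allylation of the primary nitroalkane (allyl methyl carbonate, Pd(PPh3)4, THF) gives the allylated nitro diene F2. Ring‑closing metathesis of the two vinyl groups (second‑generation Grubbs catalyst, CH2Cl2, 40 °C) forms the same C4=C5 bond and comes back to the route at 12.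

Step 13. Hydrolysis may be poorly regioselective between the two methoxy groups, and the acid may induce cyclisation of the new hydroxyl onto the side‑chain alkene or migration of the ring alkene. The fallback sets out from 20 and fixes the free hydroxyl by the protecting‑group pattern. 2‑Methoxy‑1,4‑benzoquinone is converted by Thiele–Winter acetoxylation (Ac2O, H2SO4 cat.) into 5‑methoxybenzene‑1,2,4‑triyl triacetate F6. Methanolysis (K2CO3, MeOH, argon) gives 5‑methoxybenzene‑1,2,4‑triol F7, and MeOCH2Cl with i‑Pr2NEt gives 1‑methoxy‑2,4,5‑tris(methoxymethoxy)benzene F8. Lithiation between the two flanking methoxymethoxy groups (n‑BuLi, THF) gives the aryllithium F9, and alkylation with 20 (CuI cat.) gives the tris(methoxymethyl) ether F10. Mild acetal cleavage (HCl in MeOH, 0 °C) gives the side‑chain triol F11, whose air oxidation as a hydroxyhydroquinone comes back to the route at 25.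

Step 5. Hydrogenation of the hindered ring alkene next to C6 may be slow, and forcing it may reduce the chain alkene or the nitro group. The fallback sets out from 12 and uses the ring alkene instead of removing it. The Nef reaction of step 6 (NaOMe; then TiCl3, NH4OAc), via the sodium nitronate F3, gives the β,γ‑unsaturated ketone F4. DBU (cat.) in CH2Cl2 moves the alkene into conjugation to give the cyclohexenone F5. Conjugate reduction with LiBH(s‑Bu)3 (THF, −78 °C) generates the C2=C3 enolate regiospecifically and comes back to the route at 16, which is triflated as in step 7.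

Further compounds
F1 | step 4 | tert-butyl{[(2E,6S)-3,7,7-trimethyl-6-(nitromethyl)nona-2,8-dien-1-yl]oxy}diphenylsilane | C=CC(C)(C)[C@@H](C[N+](=O)[O-])CC/C(C)=C/CO[Si](c1ccccc1)(c1ccccc1)C(C)(C)C
F2 | step 4 | tert-butyl{[(2E,6S)-3,7,7-trimethyl-6-(1-nitrobut-3-en-1-yl)nona-2,8-dien-1-yl]oxy}diphenylsilane | C=CC(C)(C)[C@@H](C(CC=C)[N+](=O)[O-])CC/C(C)=C/CO[Si](c1ccccc1)(c1ccccc1)C(C)(C)C
F3 | step 5 | sodium nitronate of 12 | [Na+].[O-][N+]([O-])=C1CC=CC(C)(C)[C@@H]1CC/C(C)=C/CO[Si](c1ccccc1)(c1ccccc1)C(C)(C)C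
F4 | step 5 | (2S)-2-[(3E)-5-[(tert-butyldiphenylsilyl)oxy]-3-methylpent-3-en-1-yl]-3,3-dimethylcyclohex-4-en-1-one | O=C1CC=CC(C)(C)[C@@H]1CC/C(C)=C/CO[Si](c1ccccc1)(c1ccccc1)C(C)(C)C
F5 | step 5 | (6S)-6-[(3E)-5-[(tert-butyldiphenylsilyl)oxy]-3-methylpent-3-en-1-yl]-5,5-dimethylcyclohex-2-en-1-one | O=C1C=CCC(C)(C)[C@@H]1CC/C(C)=C/CO[Si](c1ccccc1)(c1ccccc1)C(C)(C)C
F6 | step 13 | 5-methoxybenzene-1,2,4-triyl triacetate | COc1cc(OC(C)=O)c(OC(C)=O)cc1OC(C)=O
F7 | step 13 | 5-methoxybenzene-1,2,4-triol | COc1cc(O)c(O)cc1O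
F8 | step 13 | 1-methoxy-2,4,5-tris(methoxymethoxy)benzene | COc1cc(OCOC)c(OCOC)cc1OCOC
F9 | step 13 | [3-methoxy-2,5,6-tris(methoxymethoxy)phenyl]lithium | COc1cc(OCOC)c(OCOC)c([Li])c1OCOC
F10 | step 13 | 1-methoxy-2,4,5-tris(methoxymethoxy)-3-[(2E)-3-methyl-5-[(1S)-2,6,6-trimethylcyclohex-2-en-1-yl]pent-2-en-1-yl]benzene | COc1cc(OCOC)c(OCOC)c(C/C=C(\C)CC[C@@H]2C(C)=CCCC2(C)C)c1OCOC
F11 | step 13 | 5-methoxy-3-[(2E)-3-methyl-5-[(1S)-2,6,6-trimethylcyclohex-2-en-1-yl]pent-2-en-1-yl]benzene-1,2,4-triol | COc1cc(O)c(O)c(C/C=C(\C)CC[C@@H]2C(C)=CCCC2(C)C)c1O
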